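**Retrosynthetic overview**

1. Target 25 ⇒ C-6–C-7 bond (oxonane, last ring) by Nozaki–Hiyama–Kishi closure of a C-7 alkenyl bromide onto a C-6 aldehyde (24), with the C-4 octanoate already in place.
2. Oxepane ⇒ 7-exo opening at C-3 of a reagent-controlled 3,4-epoxide by the C-16 hydroxyl (this also sets C-4); C-2–C-3 bond ⇒ transfer of a (Z)-alkenyl group to the C-2 oxocarbenium ion of bicyclic acetal 13; C-11 methyl carbinol ⇒ sulfoxonium-ylide epoxide, then hydride.
3. Key disconnection: the cyclohexanone and the oxolane of 13 arise together from cyclopentyl silyl ether 11 (cis C-9/C-10 epoxide on C-11, dimethoxymethyl C-2 on C-1). A semipinacol 1,2-shift of C-1 from C-11 to C-10 enlarges the five-membered carbocycle (C-11, C-12, C-13, C-14, C-1) to the six-membered one, and the C-9 oxygen then closes onto C-2.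
4. Enabling feature: in the cyclohexane the oxygen-bearing carbon C-11 is flanked by ring-fusion carbon C-10, whose exocyclic neighbour C-9 is an ether carbon of the oxolane. This C-11(O)–C-10–C-9(O) triad is the 2-(1-hydroxyalkyl)cycloalkanone pattern of an epoxy-carbinol ring enlargement, and the other oxolane carbon C-2 sits on the migrating atom C-1 at acetal level.
5. 11 ⇐ cyclopent-2-enone by asymmetric Mukaiyama–Michael addition (C-14, C-15), orthoformate trapping (C-1, C-2) and ethynylation/allylation/semi-hydrogenation (C-7 to C-10). Ring order: cyclopentane (bought) → cyclohexane + oxolane (step 8) → oxepane (step 14) → oxonane (step 18).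

Key step: step 8

Remark (numbering): eunicellane numbering is used for all intermediates: C-1/C-10 ring fusion, C-2 and C-9 oxolane ether carbons, C-3 (methyl, oxepane oxygen), C-4 (octanoate), C-6 (carbinol), C-7 (methylidene), C-11 (methyl carbinol), C-14 (side-chain carbon), C-15 (methyl), C-16 (CH2O).
Remark (assumption): the sense of induction of the chiral catalysts in steps 2 and 14 is assigned from the accepted open and spiro transition-state models; if a model fails, the antipodal catalyst would be used.
Remark (assumption): 3-(tert-butyldiphenylsilyloxy)propanal (14) is taken as a catalogue compound.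

**Route**

Step 1
Reactants: 1 methyl propanoate
Product: 2 (E)-1-methoxy-1-(trimethylsilyloxy)prop-1-ene
Conditions: LiN(i-Pr)2, THF, −78 °C; Me3SiCl, −78 °C → rt
Reagents that add atoms: chlorotrimethylsilane, C[Si](C)(C)Cl
Why: kinetic deprotonation of the ester in THF without a polar cosolvent followed by O-silylation should give the (E)-configured ketene silyl acetal.

Step 2
Reactants: 2 (E)-1-methoxy-1-(trimethylsilyloxy)prop-1-ene; 3 cyclopent-2-en-1-one
Product: 5 methyl (2R)-2-[(1R,2R)-2-(dimethoxymethyl)-3-oxocyclopentyl]propanoate, via silyl enol ether 4 (not isolated)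
Conditions: (R)-o-tolyl-CBS-oxazaborolidine·HNTf2 (20 mol %), CH2Cl2, −78 °C; then HC(OMe)3, Me3SiOTf (10 mol %), −78 → −40 °C
Reagents that add atoms: trimethyl orthoformate, COC(OC)OC
Why: a catalytic asymmetric Mukaiyama–Michael addition through an open antiperiplanar transition state (enone face chosen by the catalyst, C-15 methyl placed beside H-14) should set C-14 and C-15 and leave the regiodefined enol silane 4, which the dimethoxycarbenium ion then alkylates anti to the C-14 substituent (Mukaiyama-type orthoester alkylation) to give the 1,14-trans keto acetal.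

Step 3
Reactants: 5 methyl (2R)-2-[(1R,2R)-2-(dimethoxymethyl)-3-oxocyclopentyl]propanoate
Product: 6 methyl (2R)-2-[(1R,2S,3R)-2-(dimethoxymethyl)-3-ethynyl-3-hydroxycyclopentyl]propanoate (hydroxyl cis to the dimethoxymethyl group)
Conditions: HC≡CMgBr, CeCl3, THF, −78 °C
Reagents that add atoms: ethynylmagnesium bromide, C#C[Mg]Br
Why: the weakly basic alkynylcerium reagent should add to the ketone only (ester untouched, no β-elimination of the acetal) from the face anti to the neighbouring dimethoxymethyl group, which fixes C-11.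

Step 4
Reactants: 6 ethynyl carbinol (as named in step 3); 7 2,3-dibromoprop-1-ene
Product: 8 enyne carbinol: 6 carrying a 4-bromopent-4-en-1-yn-1-yl group in place of ethynyl
Conditions: CuI (cat.), K2CO3, Bu4NI (cat.), DMF, rt
Reagents that add atoms: none
Why: copper-acetylide substitution at the allylic bromide (terminal-alkyne allylation) should form the C-8–C-9 bond and leave the vinylic bromide for the last step.

Step 5
Reactants: 8 enyne carbinol
Product: 9 (Z)-allylic alcohol: tertiary carbinol bearing the (1Z)-4-bromopenta-1,4-dien-1-yl chain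
Conditions: H2 (1 atm), Pd/CaCO3 poisoned with Pb(OAc)2 (Lindlar catalyst), quinoline, EtOAc, rt
Reagents that add atoms: none
Why: syn semi-hydrogenation of the internal alkyne should give the (Z)-alkene needed for a cis-epoxide, the alkenyl bromide being inert to the poisoned catalyst.

Step 6
Reactants: 9 (Z)-allylic alcohol
Product: 10 trimethylsilyl ether of 9
Conditions: 1-(trimethylsilyl)imidazole, CH2Cl2, rt
Reagents that add atoms: 1-(trimethylsilyl)imidazole, C[Si](C)(C)n1ccnc1
Why: neutral silylation of the tertiary alcohol switches off hydroxyl direction in the epoxidation and installs the silyloxy group that drives the later 1,2-shift.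

Step 7
Reactants: 10 silyl ether
Product: 11 cis-C-9/C-10 epoxide of 10 (epoxy silyl ether, configuration as in the SMILES)
Conditions: mCPBA, NaHCO3, CH2Cl2, 0 °C
Reagents that add atoms: 3-chloroperoxybenzoic acid, OOC(=O)c1cccc(Cl)c1
Why: Prilezhaev epoxidation of the only electron-rich alkene (the bromoalkene is deactivated); allylic 1,3-strain in the (Z)-alkene leaves only C-10–C-11 rotamers that expose the face remote from the silyloxy group and the branched ring carbon C-1, so the cis-epoxide with the required C-9/C-10 configuration should predominate.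

Step 8
Reactants: 11 epoxy silyl ether
Product: 13 bicyclic keto acetal: cis-fused 2-methoxy-oxolane/cyclohexanone (C-11 ketone, C-9 bromoallyl, C-14 propanoate side chain; C-2 anomer mixture), via silyloxy ketone 12 (not isolated)
Conditions: Me3SiOTf (20 mol %), 2,6-di-tert-butyl-4-methylpyridine (30 mol %), CH2Cl2, −78 → −20 °C
Reagents that add atoms: none
Why: Me3SiOTf silylates the epoxide oxygen, and the C-11–C-1 bond, antiperiplanar to the breaking C-10–O bond, shifts to C-10 while the silyloxy group at C-11 becomes the ketone (semipinacol rearrangement, cyclopentane to cyclohexanone, giving 12 after silyl transfer to the C-9 oxygen); on warming the same catalyst ionises the dimethyl acetal, the C-9 silyl ether oxygen adds to the C-2 oxocarbenium ion, and Me3SiOMe leaves with regeneration of the catalyst. The closest known reactions are the Lewis-acid rearrangement of 2,3-epoxy silyl ethers to aldols with ring enlargement of 1-oxiranylcycloalkanols, and the silyl-triflate-catalysed exchange of acetals with silyl ethers. The six-membered carbocycle closes by the suprafacial 1,2-alkyl shift (enlargement by one atom, C-10 inserted between C-11 and C-1), the oxolane by 5-exo-trig attack of oxygen on the oxocarbenium ion. C-10 is set by inversion at the epoxide carbon, C-1 migrates with retention and C-9 keeps its epoxide configuration, so the cis relation of H-1 and H-10 and the C-9 centre follow from the epoxide of step 7; C-2 forms as an anomer mixture that converges in step 11. The step needs migration of C-1 and not of C-12: C-1 is the more substituted carbon, the rotamer with C-1 anti to the epoxide C–O bond keeps the activated oxygen beside the small CH2 group, and the shift is run at −78 °C before the acetal, whose ionisation would deactivate C-1, reacts on warming.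

Step 9
Reactants: 14 3-(tert-butyldiphenylsilyloxy)propanal
Product: 15 (Z)-5-(tert-butyldiphenylsilyloxy)-2-iodopent-2-ene
Conditions: EtPPh3I, n-BuLi, THF, rt; I2, −78 °C; NaN(SiMe3)2, −78 °C; then 14, −78 → −20 °C
Reagents that add atoms: ethyltriphenylphosphonium iodide, CC[P+](c1ccccc1)(c1ccccc1)c1ccccc1.[I-]; iodine, II
Why: Stork–Zhao-type olefination with the α-iodoethylidene ylide should give the (Z)-2-iodoalkene (iodine cis to the chain) through the kinetic cis-oxaphosphetane.

Step 10
Reactants: 15 (Z)-alkenyl iodide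
Product: 16 potassium (E)-[5-(tert-butyldiphenylsilyloxy)pent-2-en-2-yl]trifluoroborate (boron cis to the chain)
Conditions: t-BuLi (2 equiv), Et2O, −78 °C; B(OMe)3, −78 °C → rt; KHF2, MeOH/H2O
Reagents that add atoms: trimethyl borate, COB(OC)OC; potassium hydrogen difluoride, F.[F-].[K+]
Why: iodine–lithium exchange and borylation proceed with retention of alkene geometry, and KHF2 converts the boronate into the bench-stable trifluoroborate.

Step 11
Reactants: 13 bicyclic keto acetal; 16 alkenyltrifluoroborate
Product: 17 C-2 alkenyl ketone: oxolane carrying the (Z)-C-3(Me)=C-4H–CH2CH2OTBDPS group at C-2 on the convex face, C-11 ketone, methyl ester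
Conditions: BF3·OEt2 (2 equiv), MeCN/CH2Cl2, −40 → 0 °C; aq. NaHCO3
Reagents that add atoms: none
Why: BF3 generates the bicyclic C-2 oxocarbenium ion and the alkenyldifluoroborane formed in situ transfers its alkenyl group with retention of geometry to the convex face, anti to C-14 on the neighbouring carbon (substitution of an O,O-acetal by an organotrifluoroborate), which sets C-2 with the oxonane carbons C-3 and C-8 cis.

Step 12
Reactants: 17 C-2 alkenyl ketone
Product: 18 C-11 spiro-epoxide (oxygen axial, on the face of H-10)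
Conditions: Me3S(O)I, NaH, DMSO/THF, 0 °C → rt
Reagents that add atoms: trimethylsulfoxonium iodide, C[S+](C)(C)=O.[I-]
Why: Corey–Chaykovsky epoxidation with the sulfoxonium ylide adds reversibly and should close through the betaine with the new C–C bond equatorial, placing the oxygen axial on the convex face as C-11 requires; the ester and alkenes are untouched.

Step 13
Reactants: 18 spiro-epoxide
Product: 19 diol: C-11 tertiary methyl carbinol and C-16 primary alcohol
Conditions: LiAlH4, THF, 0 °C
Reagents that add atoms: none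
Why: hydride opens the spiro-epoxide at its CH2 terminus, giving the tertiary alcohol with the configuration fixed in step 12, and reduces the methyl ester to the C-16 alcohol in the same operation.

Step 14
Reactants: 19 diol
Product: 21 oxepane diol: C-3–O–C-16 ether closed, free C-4 and C-11 hydroxyls, C-6 silyl ether, via epoxide 20 (not isolated)
Conditions: D-fructose-derived Shi ketone (30 mol %), KHSO5 (as 2KHSO5·KHSO4·K2SO4), K2CO3, Bu4NHSO4, MeCN/CH2(OMe)2/aq. buffer, 0 °C; then CSA (10 mol %), CH2Cl2, 0 °C
Reagents that add atoms: potassium peroxymonosulfate, [K+].[O-]S(=O)(=O)OO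
Why: reagent-controlled Shi epoxidation of the trisubstituted (Z)-alkene (spiro transition state; the bromoalkene is inert) should give the (3R,4R)-epoxide, which the C-16 hydroxyl opens under acid at the tertiary carbon C-3 in the 7-exo mode with inversion, closing the oxepane and releasing the C-4 alcohol with the correct configuration (the C-11 hydroxyl is trans to C-2 on the cyclohexane and cannot reach C-3).

Step 15
Reactants: 21 oxepane diol
Product: 22 C-4 octanoate
Conditions: octanoyl chloride, pyridine, DMAP (cat.), CH2Cl2, 0 °C → rt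
Reagents that add atoms: octanoyl chloride, CCCCCCCC(=O)Cl
Why: nucleophilic-catalysed acylation takes the secondary C-4 alcohol, while the tertiary C-11 alcohol is unreactive under these conditions.

Step 16
Reactants: 22 C-4 octanoate
Product: 23 C-6 primary alcohol
Conditions: HF·pyridine, pyridine/THF, 0 °C → rt
Reagents that add atoms: none
Why: fluoride-mediated cleavage of the silyl ether under buffered conditions leaves the ester, the ethers and the alkenyl bromide intact.

Step 17
Reactants: 23 C-6 primary alcohol
Product: 24 C-6 aldehyde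
Conditions: Dess–Martin periodinane, NaHCO3, CH2Cl2, rt
Reagents that add atoms: none
Why: Dess–Martin oxidation converts the primary alcohol into the aldehyde without touching the tertiary alcohol or epimerising neighbouring centres.

Step 18
Reactants: 24 C-6 aldehyde
Product: 25 target compound
Conditions: CrCl2, NiCl2 (cat.), DMSO, rt, high dilution
Reagents that add atoms: none
Why: Nozaki–Hiyama–Kishi reaction: zerovalent nickel inserts into the alkenyl bromide, transmetalation gives the alkenyl species of trivalent chromium, and its addition to the aldehyde closes the oxonane and forms the C-6 allylic alcohol beside the C-7 methylidene; the rigid tricyclic core should expose one aldehyde face and so set C-6.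

**Compound list**

1 | methyl propanoate | CCC(=O)OC | starting material
2 | (E)-1-methoxy-1-(trimethylsilyloxy)prop-1-ene | C/C=C(/O[Si](C)(C)C)OC | intermediate
3 | cyclopent-2-en-1-one | O=C1C=CCC1 | starting material
4 | methyl (2R)-2-[(1R)-3-(trimethylsilyloxy)cyclopent-2-en-1-yl]propanoate (silyl enol ether) | C[Si](C)(C)OC1=C[C@@H](CC1)[C@@H](C)C(=O)OC | intermediate
5 | methyl (2R)-2-[(1R,2R)-2-(dimethoxymethyl)-3-oxocyclopentyl]propanoate | O=C1CC[C@@H]([C@@H](C)C(=O)OC)[C@@H]1C(OC)OC | intermediate
6 | methyl (2R)-2-[(1R,2S,3R)-2-(dimethoxymethyl)-3-ethynyl-3-hydroxycyclopentyl]propanoate | C#C[C@@]1(O)CC[C@@H]([C@@H](C)C(=O)OC)[C@@H]1C(OC)OC | intermediate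
7 | 2,3-dibromoprop-1-ene | C=C(Br)CBr | starting material
8 | enyne carbinol (6 with a 4-bromopent-4-en-1-yn-1-yl group at C-11) | C=C(Br)CC#C[C@@]1(O)CC[C@@H]([C@@H](C)C(=O)OC)[C@@H]1C(OC)OC | intermediate
9 | (Z)-allylic alcohol ((1Z)-4-bromopenta-1,4-dien-1-yl carbinol) | C=C(Br)C/C=C\[C@@]1(O)CC[C@@H]([C@@H](C)C(=O)OC)[C@@H]1C(OC)OC | intermediate
10 | trimethylsilyl ether of 9 | C=C(Br)C/C=C\[C@@]1(O[Si](C)(C)C)CC[C@@H]([C@@H](C)C(=O)OC)[C@@H]1C(OC)OC | intermediate
11 | cis-C-9/C-10 epoxy silyl ether | C=C(Br)C[C@@H]1O[C@@H]1[C@@]2(O[Si](C)(C)C)CC[C@@H]([C@@H](C)C(=O)OC)[C@@H]2C(OC)OC | intermediate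
12 | ring-enlarged β-silyloxy ketone (cyclohexanone with C-9 OSiMe3 and C-1 dimethoxymethyl) | C=C(Br)C[C@H](O[Si](C)(C)C)[C@@H]1C(=O)CC[C@@H]([C@@H](C)C(=O)OC)[C@@H]1C(OC)OC | intermediate
13 | bicyclic keto acetal (cis-fused 2-methoxyoxolane/cyclohexanone, C-2 anomer mixture) | C=C(Br)C[C@@H]1OC(OC)[C@H]2[C@@H](CCC(=O)[C@H]21)[C@@H](C)C(=O)OC | intermediate
14 | 3-(tert-butyldiphenylsilyloxy)propanal | O=CCCO[Si](c1ccccc1)(c1ccccc1)C(C)(C)C | starting material
15 | (Z)-5-(tert-butyldiphenylsilyloxy)-2-iodopent-2-ene | I/C(C)=C\CCO[Si](c1ccccc1)(c1ccccc1)C(C)(C)C | intermediate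
16 | potassium (E)-[5-(tert-butyldiphenylsilyloxy)pent-2-en-2-yl]trifluoroborate | [K+].F[B-](F)(F)/C(C)=C\CCO[Si](c1ccccc1)(c1ccccc1)C(C)(C)C | intermediate
17 | C-2 (Z)-alkenyl bicyclic ketone | C=C(Br)C[C@@H]1O[C@@H]([C@H]2[C@@H](CCC(=O)[C@H]21)[C@@H](C)C(=O)OC)/C(C)=C\CCO[Si](c3ccccc3)(c4ccccc4)C(C)(C)C | intermediate
18 | C-11 spiro-epoxide | C=C(Br)C[C@@H]1O[C@@H]([C@H]2[C@@H](CC[C@]3(OC3)[C@H]21)[C@@H](C)C(=O)OC)/C(C)=C\CCO[Si](c4ccccc4)(c5ccccc5)C(C)(C)C | intermediate
19 | C-11/C-16 diol | C=C(Br)C[C@@H]1O[C@@H]([C@H]2[C@@H](CC[C@](C)(O)[C@H]21)[C@@H](C)CO)/C(C)=C\CCO[Si](c3ccccc3)(c4ccccc4)C(C)(C)C | intermediate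
20 | (3R,4R)-epoxide of 19 | C=C(Br)C[C@@H]1O[C@@H]([C@H]2[C@@H](CC[C@](C)(O)[C@H]21)[C@@H](C)CO)[C@]3(C)O[C@@H]3CCO[Si](c4ccccc4)(c5ccccc5)C(C)(C)C | intermediate
21 | oxepane diol (free C-4 and C-11 hydroxyls) | C=C(Br)C[C@@H]1O[C@H]2[C@H]3[C@@H](CC[C@](C)(O)[C@H]31)[C@@H](C)CO[C@@]2(C)[C@H](O)CCO[Si](c4ccccc4)(c5ccccc5)C(C)(C)C | intermediate
22 | C-4 octanoate, C-6 silyl ether | C=C(Br)C[C@@H]1O[C@H]2[C@H]3[C@@H](CC[C@](C)(O)[C@H]31)[C@@H](C)CO[C@@]2(C)[C@H](OC(=O)CCCCCCC)CCO[Si](c4ccccc4)(c5ccccc5)C(C)(C)C | intermediate
23 | C-4 octanoate, C-6 primary alcohol | C=C(Br)C[C@@H]1O[C@H]2[C@H]3[C@@H](CC[C@](C)(O)[C@H]31)[C@@H](C)CO[C@@]2(C)[C@H](OC(=O)CCCCCCC)CCO | intermediate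
24 | C-4 octanoate, C-6 aldehyde | C=C(Br)C[C@@H]1O[C@H]2[C@H]3[C@@H](CC[C@](C)(O)[C@H]31)[C@@H](C)CO[C@@]2(C)[C@H](OC(=O)CCCCCCC)CC=O | intermediate
25 | target compound (tetracyclic 4-octanoate with free C-6 and C-11 hydroxyls and C-7 methylidene) | C=C1C[C@@H]2O[C@H]3[C@H]4[C@@H](CC[C@](C)(O)[C@H]42)[C@@H](C)CO[C@@]3(C)[C@H](OC(=O)CCCCCCC)C[C@H]1O | target

**Step count**

Total steps: 18. Longest linear sequence: 16 steps (steps 1 to 8 and 11 to 18).

**Steps most likely to fail**

Step 8. The 1,2-shift may take the other ring bond (migration of the unbranched C-12, because the acetal on C-1 is inductively deactivating), or the acetal may ionise before the epoxide and shut down migration of C-1. The fallback sets out from silyl enol ether 4 and returns at 13; it replaces the acetal by a vinyl group, so that the migrating carbon is allylic and carries no oxygen. The solution of 4 would be coupled with vinyl bromide (Pd2(dba)3, P(t-Bu)3, Bu3SnF, toluene) to give the trans 2-vinyl ketone F1. The operations of steps 3 to 7 would then give the ethynyl carbinol F2, the enyne carbinol F3, the (Z)-allylic alcohol F4, its trimethylsilyl ether F5 and the cis-epoxide F6. Rearrangement of F6 with Me3SiOTf at −78 °C should give the ring-enlarged β-silyloxy ketone F7 without a close competition between migrating groups. Lemieux–Johnson cleavage of the vinyl group (OsO4 cat., NaIO4, 2,6-lutidine, dioxane/H2O; the bromoalkene is electron-poor) followed by CSA in methanol would close the lactol and deliver methyl acetal 13.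

Step 14. Under acid the trisubstituted epoxide may undergo a Meinwald-type hydride or alkyl shift, or the seven-membered ring may close too slowly to compete. The fallback sets out from 19 and returns at 21; it makes C-16 the electrophile and a C-3 alkoxide the nucleophile. Selective mesylation of the primary alcohol (MsCl, Et3N, CH2Cl2, −20 °C) would give the C-16 mesylate F8, and Shi epoxidation as in step 14 the epoxy mesylate F9. Hydrolysis with water as external nucleophile (HClO4 cat., THF/H2O), opening at the tertiary carbon C-3 with inversion, would give the 3,4-diol mesylate F10. NaH in THF would then close the oxepane by intramolecular Williamson etherification of the C-3 alkoxide onto C-16, giving 21.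

Step 12. The basic ylide may enolise the β-alkoxy ketone (epimerisation at C-10 or β-elimination that opens the oxolane), or the facial bias of the epoxide closure may be insufficient. The fallback sets out from 17 and returns at 19; it avoids base and builds the carbinol by hydration. Takai–Lombardo methylenation (Zn, CH2Br2, TiCl4, THF) would give the C-11 methylidene compound F11. Oxymercuration–demercuration (Hg(OAc)2, THF/H2O; NaBH4, NaOH), which is fastest at the 1,1-disubstituted alkene and delivers water axially from the convex face, would give the tertiary alcohol ester F12. LiAlH4 reduction of the ester would then give 19.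

**Further compounds**

F1 | step 8 | methyl (2R)-2-[(1R,2S)-2-ethenyl-3-oxocyclopentyl]propanoate (trans 2-vinyl ketone) | O=C1CC[C@@H]([C@@H](C)C(=O)OC)[C@@H]1C=C
F2 | step 8 | ethynyl carbinol of the vinyl series | C#C[C@@]1(O)CC[C@@H]([C@@H](C)C(=O)OC)[C@@H]1C=C
F3 | step 8 | enyne carbinol of the vinyl series | C=C(Br)CC#C[C@@]1(O)CC[C@@H]([C@@H](C)C(=O)OC)[C@@H]1C=C
F4 | step 8 | (Z)-allylic alcohol of the vinyl series | C=C(Br)C/C=C\[C@@]1(O)CC[C@@H]([C@@H](C)C(=O)OC)[C@@H]1C=C
F5 | step 8 | trimethylsilyl ether of the vinyl series | C=C(Br)C/C=C\[C@@]1(O[Si](C)(C)C)CC[C@@H]([C@@H](C)C(=O)OC)[C@@H]1C=C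
F6 | step 8 | cis-epoxide of the vinyl series | C=C(Br)C[C@@H]1O[C@@H]1[C@@]2(O[Si](C)(C)C)CC[C@@H]([C@@H](C)C(=O)OC)[C@@H]2C=C
F7 | step 8 | ring-enlarged β-silyloxy ketone of the vinyl series | C=C(Br)C[C@H](O[Si](C)(C)C)[C@@H]1C(=O)CC[C@@H]([C@@H](C)C(=O)OC)[C@@H]1C=C
F8 | step 14 | C-16 mesylate of 19 | C=C(Br)C[C@@H]1O[C@@H]([C@H]2[C@@H](CC[C@](C)(O)[C@H]21)[C@@H](C)COS(C)(=O)=O)/C(C)=C\CCO[Si](c3ccccc3)(c4ccccc4)C(C)(C)C
F9 | step 14 | (3R,4R)-epoxy mesylate | C=C(Br)C[C@@H]1O[C@@H]([C@H]2[C@@H](CC[C@](C)(O)[C@H]21)[C@@H](C)COS(C)(=O)=O)[C@]3(C)O[C@@H]3CCO[Si](c4ccccc4)(c5ccccc5)C(C)(C)C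
F10 | step 14 | 3,4-diol mesylate | C=C(Br)C[C@@H]1O[C@@H]([C@H]2[C@@H](CC[C@](C)(O)[C@H]21)[C@@H](C)COS(C)(=O)=O)[C@@](C)(O)[C@H](O)CCO[Si](c3ccccc3)(c4ccccc4)C(C)(C)C
F11 | step 12 | C-11 methylidene compound | C=C(Br)C[C@@H]1O[C@@H]([C@H]2[C@@H](CCC(=C)[C@H]21)[C@@H](C)C(=O)OC)/C(C)=C\CCO[Si](c3ccccc3)(c4ccccc4)C(C)(C)C
F12 | step 12 | C-11 tertiary alcohol methyl ester | C=C(Br)C[C@@H]1O[C@@H]([C@H]2[C@@H](CC[C@](C)(O)[C@H]21)[C@@H](C)C(=O)OC)/C(C)=C\CCO[Si](c3ccccc3)(c4ccccc4)C(C)(C)C
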